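Everything rests on cutting the C11–C12 bond (labdane-type numbering), the CH2–CH2 link whose two carbons are both allylic: C11 to the tetrasubstituted ring-B alkene C8=C9 of the decalin, C12 to the enal C13=C14. A photoredox decarboxylative allylation exploits exactly this 1,5-diene array: the C8–C9–C11 allyl radical, released from a sclareolide-derived acid whose lactone carbonyl is lost as CO2, adds through C11 to the exo-methylene C12 of a 2-formylallyl acetate, and acetate loss from C14 creates the (E)-enal in the same operation. The precursors are the redox-active ester of the Δ8-homodrimenic acid and the complete, unprotected (R)-butenolide acceptor, so the union is the last step.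

Key step: step 13

Remark: labdane-type numbering is used (C8=C9 ring alkene, C13=C14 enal, C15 the CH2 next to the lactone, C5′ the butenolide stereocentre); 2-bromo-3,3-diethoxyprop-1-ene, trimethyl(vinyloxy)silane and the bisphosphoramide catalyst are taken as purchasable.

Step 1
Reactants: 1 (+)-sclareolide
Product: 2 methyl 2-[(4aS,8aS)-2,5,5,8a-tetramethyl-3,4,4a,5,6,7,8,8a-octahydronaphthalen-1-yl]acetate
Conditions: conc. H2SO4, MeOH, reflux
Reagents that add atoms: methanol, CO
Why: Fischer-type acid-catalysed methanolysis of the tertiary lactone and E1 loss of the C8 oxygen under equilibrating conditions should favour the tetrasubstituted C8=C9 olefin (Zaitsev control), with C5 and C10 untouched.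

Step 2
Reactants: 2 methyl ester
Product: 3 2-[(4aS,8aS)-2,5,5,8a-tetramethyl-3,4,4a,5,6,7,8,8a-octahydronaphthalen-1-yl]acetic acid
Conditions: LiOH·H2O, THF/MeOH/H2O, 50 °C; then 1 M HCl, 0 °C
Reagents that add atoms: lithium hydroxide, [Li+].[OH-]
Why: Ester saponification should proceed without moving the tetrasubstituted β,γ-double bond, and the brief cold acidification is too mild to re-lactonise.

Step 3
Reactants: 3 acid
Product: 4 1,3-dioxoisoindolin-2-yl 2-[(4aS,8aS)-2,5,5,8a-tetramethyl-3,4,4a,5,6,7,8,8a-octahydronaphthalen-1-yl]acetate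
Conditions: N-hydroxyphthalimide, DIC, DMAP (cat.), CH2Cl2, rt
Reagents that add atoms: N-hydroxyphthalimide, O=C1N(O)C(=O)c2ccccc12
Why: Steglich-type carbodiimide esterification should give the redox-active N-acyloxyphthalimide needed for single-electron decarboxylation.

Step 4
Reactants: 5 2-methylenepropane-1,3-diol
Product: 6 2-{[(tert-butyldiphenylsilyl)oxy]methyl}prop-2-en-1-ol
Conditions: NaH (1.0 equiv), THF, 0 °C; then TBDPSCl (1.0 equiv)
Reagents that add atoms: tert-butyl(chloro)diphenylsilane, CC(C)(C)[Si](Cl)(c1ccccc1)c1ccccc1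
Why: Monosilylation of the symmetrical diol through its sparingly soluble monosodium alkoxide should give the mono-ether, and TBDPS is chosen to survive the acidic methanol quench of step 6.

Step 5
Reactants: 6 mono-silyl ether
Product: 7 2-{[(tert-butyldiphenylsilyl)oxy]methyl}prop-2-enal
Conditions: MnO2, CH2Cl2, rt
Reagents that add atoms: none
Why: MnO2 oxidation of the primary allylic alcohol should stop cleanly at the 2-substituted acrolein.

Step 6
Reactants: 7 enal, 8 trimethyl(vinyloxy)silane
Product: 10 (R)-2-{[(tert-butyldiphenylsilyl)oxy]methyl}-5,5-dimethoxypent-1-en-3-ol, via trichlorosilyl aldolate 9 (not isolated)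
Conditions: SiCl4 (1.5 equiv), (R,R)-BINAM-derived bisphosphoramide (5 mol%), i-Pr2NEt (10 mol%), CH2Cl2, −78 °C; then MeOH, −78 → 0 °C; aq. NaHCO3
Reagents that add atoms: methanol, CO
Why: Lewis-base-catalysed, SiCl4-mediated Mukaiyama aldol addition of the acetaldehyde enolsilane, in which the chiral phosphoramide-bound trichlorosilyl cation should expose the Re face of the enal and set the (R)-carbinol that becomes C5′ (the antipodal catalyst is equally available), the methanol quench turning the α-chloro silyl ether into the dimethyl acetal.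

Step 7
Reactants: 10 hydroxy acetal
Product: 11 (R)-2-{[(tert-butyldiphenylsilyl)oxy]methyl}-5,5-dimethoxypent-1-en-3-yl acrylate
Conditions: acryloyl chloride, Et3N, CH2Cl2, 0 °C
Reagents that add atoms: acryloyl chloride, C=CC(=O)Cl
Why: O-acylation of the secondary allylic alcohol proceeds with retention at the carbinol and installs the second olefin for ring closure.

Step 8
Reactants: 11 acrylate
Product: 12 (R)-4-{[(tert-butyldiphenylsilyl)oxy]methyl}-5-(2,2-dimethoxyethyl)furan-2(5H)-one
Conditions: Grubbs second-generation catalyst (5 mol%), toluene, 80 °C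
Reagents that add atoms: none
Why: Ring-closing metathesis between the acrylate and the only other olefin, the 1,1-disubstituted alkene, should close the five-membered butenolide with loss of ethylene and no change at C5′.

Step 9
Reactants: 12 butenolide acetal
Product: 13 2-[(2R)-3-{[(tert-butyldiphenylsilyl)oxy]methyl}-5-oxo-2,5-dihydrofuran-2-yl]acetaldehyde
Conditions: TFA/H2O (9:1), CH2Cl2, 0 °C
Reagents that add atoms: water, O
Why: Acid-catalysed acetal hydrolysis should unmask the aldehyde under conditions that keep the TBDPS ether and avoid base-induced β-elimination of the lactone oxygen.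

Step 10
Reactants: 13 aldehyde, 14 2-bromo-3,3-diethoxyprop-1-ene
Product: 15 (5R)-4-{[(tert-butyldiphenylsilyl)oxy]methyl}-5-[3-(diethoxymethyl)-2-hydroxybut-3-en-1-yl]furan-2(5H)-one (both carbinol epimers)
Conditions: CrCl2 (4 equiv), NiCl2 (2 mol%), DMF, rt
Reagents that add atoms: none
Why: Nozaki–Hiyama–Kishi coupling, in which the alkenylchromium(III) reagent adds only to the aldehyde under non-basic conditions that spare the β-acyloxy aldehyde and the lactone; the new C14 carbinol forms as both epimers, which is immaterial because C14 becomes sp2 in step 13.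

Step 11
Reactants: 15 allylic alcohol
Product: 16 1-[(2R)-3-{[(tert-butyldiphenylsilyl)oxy]methyl}-5-oxo-2,5-dihydrofuran-2-yl]-3-(diethoxymethyl)but-3-en-2-yl acetate (both epimers)
Conditions: Ac2O, pyridine, DMAP (cat.), CH2Cl2, 0 °C → rt
Reagents that add atoms: acetic anhydride, CC(=O)OC(C)=O
Why: Acetylation of the secondary alcohol installs the leaving group at C14 while the primary alcohol is still silylated and the alkene is not yet activated towards allylic transposition.

Step 12
Reactants: 16 acetate
Product: 18 3-formyl-1-[(2R)-3-(hydroxymethyl)-5-oxo-2,5-dihydrofuran-2-yl]but-3-en-2-yl acetate (both epimers), via desilylated diethyl acetal 17 (not isolated)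
Conditions: HF·pyridine, THF, 0 °C → rt; then 1 M aq. HCl, rt
Reagents that add atoms: water, O
Why: Fluoride desilylation of the primary TBDPS ether followed by aqueous acid hydrolysis of the diethyl acetal should unmask the alcohol and the 2-substituted acrolein without touching the secondary allylic acetate or the lactone.

Step 13
Reactants: 4 redox-active ester (1.5 equiv), 18 2-formylallyl acetate
Product: 19 (E)-4-[(2R)-3-(hydroxymethyl)-5-oxo-2,5-dihydrofuran-2-yl]-2-{2-[(4aS,8aS)-2,5,5,8a-tetramethyl-3,4,4a,5,6,7,8,8a-octahydronaphthalen-1-yl]ethyl}but-2-enal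
Conditions: Ru(bpy)3(PF6)2 (2 mol%), Hantzsch ester (1.5 equiv), degassed MeCN/CH2Cl2, blue LEDs, rt
Reagents that add atoms: none
Why: Photoexcited Ru(II) is reduced by the Hantzsch ester to Ru(I), which transfers an electron to 4; fragmentation expels phthalimide anion and CO2 and leaves the C8–C9–C11 allyl radical, which adds to the unsubstituted methylene C12 of 18 (Giese addition), and the α-formyl radical at C13 is then reduced to the enolate, which expels acetate from C14 (E1cB, radical–polar crossover) to give the C13=C14 enal. The closest known reaction type is the photoredox decarboxylative allylation of N-acyloxyphthalimides with Morita–Baylis–Hillman acetates (radical addition–elimination). No ring is closed and no stereocentre is formed; the only new stereo-element, the C13=C14 geometry, is under thermodynamic and A(1,3) control that places C15 trans to the formyl group (E), while C5, C10 and C5′ are untouched under these base-free, room-temperature conditions. The step needs regioselectivity within the allyl radical (C11 versus C8), secured because bonding at C8 would build a quaternary centre next to quaternary C10 whereas primary C11 is open and regenerates the tetrasubstituted C8=C9 alkene, and chemoselectivity for the formyl-activated 1,1-disubstituted alkene over the β,β-disubstituted butenolide, secured by the accessible terminal CH2.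

Compound list
1 | (+)-sclareolide, (3aR,5aS,9aS,9bR)-3a,6,6,9a-tetramethyldecahydronaphtho[2,1-b]furan-2(1H)-one | C[C@]12CCCC(C)(C)[C@@H]1CC[C@@]1(C)OC(=O)C[C@H]21 | starting material
2 | methyl 2-[(4aS,8aS)-2,5,5,8a-tetramethyl-3,4,4a,5,6,7,8,8a-octahydronaphthalen-1-yl]acetate | CC1=C(CC(=O)OC)[C@@]2(C)CCCC(C)(C)[C@@H]2CC1 | intermediate
3 | 2-[(4aS,8aS)-2,5,5,8a-tetramethyl-3,4,4a,5,6,7,8,8a-octahydronaphthalen-1-yl]acetic acid | CC1=C(CC(=O)O)[C@@]2(C)CCCC(C)(C)[C@@H]2CC1 | intermediate
4 | N-hydroxyphthalimide ester of 3 | CC1=C(CC(=O)ON3C(=O)c4ccccc4C3=O)[C@@]2(C)CCCC(C)(C)[C@@H]2CC1 | intermediate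
5 | 2-methylenepropane-1,3-diol | C=C(CO)CO | starting material
6 | 2-{[(tert-butyldiphenylsilyl)oxy]methyl}prop-2-en-1-ol | C=C(CO)CO[Si](c1ccccc1)(c1ccccc1)C(C)(C)C | intermediate
7 | 2-{[(tert-butyldiphenylsilyl)oxy]methyl}prop-2-enal | C=C(C=O)CO[Si](c1ccccc1)(c1ccccc1)C(C)(C)C | intermediate
8 | trimethyl(vinyloxy)silane | C=CO[Si](C)(C)C | starting material
9 | (R)-trichlorosilyl aldolate carrying the aldehyde as its α-chloro trimethylsilyl ether (either configuration at the chloro carbon) | Cl[Si](Cl)(Cl)O[C@H](CC(Cl)O[Si](C)(C)C)C(=C)CO[Si](c1ccccc1)(c1ccccc1)C(C)(C)C | intermediate (not isolated)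
10 | (R)-2-{[(tert-butyldiphenylsilyl)oxy]methyl}-5,5-dimethoxypent-1-en-3-ol | COC(OC)C[C@@H](O)C(=C)CO[Si](c1ccccc1)(c1ccccc1)C(C)(C)C | intermediate
11 | (R)-2-{[(tert-butyldiphenylsilyl)oxy]methyl}-5,5-dimethoxypent-1-en-3-yl acrylate | COC(OC)C[C@@H](OC(=O)C=C)C(=C)CO[Si](c1ccccc1)(c1ccccc1)C(C)(C)C | intermediate
12 | (R)-4-{[(tert-butyldiphenylsilyl)oxy]methyl}-5-(2,2-dimethoxyethyl)furan-2(5H)-one | COC(OC)C[C@H]1OC(=O)C=C1CO[Si](c1ccccc1)(c1ccccc1)C(C)(C)C | intermediate
13 | 2-[(2R)-3-{[(tert-butyldiphenylsilyl)oxy]methyl}-5-oxo-2,5-dihydrofuran-2-yl]acetaldehyde | O=CC[C@H]1OC(=O)C=C1CO[Si](c1ccccc1)(c1ccccc1)C(C)(C)C | intermediate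
14 | 2-bromo-3,3-diethoxyprop-1-ene (2-bromoacrolein diethyl acetal) | C=C(Br)C(OCC)OCC | starting material
15 | (5R)-4-{[(tert-butyldiphenylsilyl)oxy]methyl}-5-[3-(diethoxymethyl)-2-hydroxybut-3-en-1-yl]furan-2(5H)-one, both carbinol epimers | CCOC(OCC)C(=C)C(O)C[C@H]1OC(=O)C=C1CO[Si](c1ccccc1)(c1ccccc1)C(C)(C)C | intermediate
16 | acetate of 15, both epimers | CCOC(OCC)C(=C)C(OC(C)=O)C[C@H]1OC(=O)C=C1CO[Si](c1ccccc1)(c1ccccc1)C(C)(C)C | intermediate
17 | 3-(diethoxymethyl)-1-[(2R)-3-(hydroxymethyl)-5-oxo-2,5-dihydrofuran-2-yl]but-3-en-2-yl acetate, both epimers | CCOC(OCC)C(=C)C(OC(C)=O)C[C@H]1OC(=O)C=C1CO | intermediate (not isolated)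
18 | 3-formyl-1-[(2R)-3-(hydroxymethyl)-5-oxo-2,5-dihydrofuran-2-yl]but-3-en-2-yl acetate, both epimers | O=CC(=C)C(OC(C)=O)C[C@H]1OC(=O)C=C1CO | intermediate
19 | (E)-4-[(2R)-3-(hydroxymethyl)-5-oxo-2,5-dihydrofuran-2-yl]-2-{2-[(4aS,8aS)-2,5,5,8a-tetramethyl-3,4,4a,5,6,7,8,8a-octahydronaphthalen-1-yl]ethyl}but-2-enal | CC1=C(CC/C(C=O)=C\C[C@H]2OC(=O)C=C2CO)[C@@]2(C)CCCC(C)(C)[C@@H]2CC1 | target

Total step count: 13. Longest linear sequence: 10 steps (steps 4–13, from 2-methylenepropane-1,3-diol); the sclareolide branch is 3 steps before the union.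

Steps most likely to fail

1. Step 13. The stabilised, hindered allyl radical may add too slowly, so that hydrogen-atom transfer from the dihydropyridine to C11 or radical dimerisation competes. The adduct radical may also be capped by hydrogen before acetate is lost, and the allylic acetate of the acceptor may undergo 1,3-shift before coupling. The fallback separates C–C bond formation from olefin formation; it sets out from 15 and 4 and comes back at 19. HF·pyridine on 15 (no acetylation) would give the diol acetal (5R)-5-[3-(diethoxymethyl)-2-hydroxybut-3-en-1-yl]-4-(hydroxymethyl)furan-2(5H)-one F1. Aqueous HCl would then give the acetate-free acceptor 3-hydroxy-4-[(2R)-3-(hydroxymethyl)-5-oxo-2,5-dihydrofuran-2-yl]-2-methylenebutanal F2. Hydrogen-terminated photoredox Giese addition of the radical from 4 (Ru(bpy)3(PF6)2, Hantzsch ester, blue LEDs) would give the saturated aldol 3-hydroxy-4-[(2R)-3-(hydroxymethyl)-5-oxo-2,5-dihydrofuran-2-yl]-2-{2-[(4aS,8aS)-2,5,5,8a-tetramethyl-3,4,4a,5,6,7,8,8a-octahydronaphthalen-1-yl]ethyl}butanal F3. Piperidinium acetate-catalysed dehydration of this α-branched aldol (aldol-condensation type, thermodynamic E control) would give 19.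

2. Step 1. Proton loss from the C8 cation may be unselective (C7–H or the C8 methyl instead of C9–H), and re-lactonisation with epimerisation at C8 may drain material. The fallback fixes the double bond by a reductive, regiospecific sequence; it sets out from 1 and comes back at 3, bypassing steps 1 and 2. α-Selenenylation of the lactone enolate (LDA, THF, −78 °C; PhSeBr) would give 11-(phenylselanyl)sclareolide F4. Oxidation (H2O2, pyridine, CH2Cl2, 0 °C) and selenoxide syn-elimination towards C9–H would give the C9=C11 butenolide 9(11)-dehydrosclareolide F5. Two-electron reduction (SmI2, THF/HMPA, t-BuOH, −78 °C) would cleave the vinylogous C8–O bond, and kinetic α-protonation of the resulting dienediolate at C11 would give 3 with the alkene locked at C8=C9.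

3. Step 6. Facial discrimination or turnover may be poor with an α-branched, silyloxymethyl-substituted acrolein, and the acidic methanol quench may erode the acetal or silyl ether. The fallback replaces catalyst control by auxiliary control; it sets out from 7 and comes back at 10. Nagao acetate aldol of 7 with (S)-3-acetyl-4-isopropylthiazolidine-2-thione (Sn(OTf)2, N-ethylpiperidine, CH2Cl2, −78 °C) would pass through a tin-chelated chair transition state with the aldehyde approaching anti to the isopropyl group, and would give the (R)-β-hydroxy N-acylthiazolidinethione F6. DIBAL-H (CH2Cl2, −78 °C) would release the auxiliary and give the β-hydroxy aldehyde (R)-4-{[(tert-butyldiphenylsilyl)oxy]methyl}-3-hydroxypent-4-enal F7. Acetalisation (HC(OMe)3, PPTS, MeOH) would give 10.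

Further compounds
F1 | step 13 | (5R)-5-[3-(diethoxymethyl)-2-hydroxybut-3-en-1-yl]-4-(hydroxymethyl)furan-2(5H)-one, both epimers | CCOC(OCC)C(=C)C(O)C[C@H]1OC(=O)C=C1CO
F2 | step 13 | 3-hydroxy-4-[(2R)-3-(hydroxymethyl)-5-oxo-2,5-dihydrofuran-2-yl]-2-methylenebutanal, both epimers | O=CC(=C)C(O)C[C@H]1OC(=O)C=C1CO
F3 | step 13 | 3-hydroxy-4-[(2R)-3-(hydroxymethyl)-5-oxo-2,5-dihydrofuran-2-yl]-2-{2-[(4aS,8aS)-2,5,5,8a-tetramethyl-3,4,4a,5,6,7,8,8a-octahydronaphthalen-1-yl]ethyl}butanal, diastereomer mixture | CC1=C(CCC(C=O)C(O)C[C@H]2OC(=O)C=C2CO)[C@@]2(C)CCCC(C)(C)[C@@H]2CC1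
F4 | step 1 | 11-(phenylselanyl)sclareolide | C[C@]12CCCC(C)(C)[C@@H]1CC[C@@]1(C)OC(=O)C([Se]c3ccccc3)[C@H]21
F5 | step 1 | 9(11)-dehydrosclareolide (C9=C11 butenolide) | C[C@]12CCCC(C)(C)[C@@H]1CC[C@@]1(C)OC(=O)C=C21
F6 | step 6 | (R)-4-{[(tert-butyldiphenylsilyl)oxy]methyl}-3-hydroxy-1-[(S)-4-isopropyl-2-thioxothiazolidin-3-yl]pent-4-en-1-one | CC(C)[C@H]1CSC(=S)N1C(=O)C[C@@H](O)C(=C)CO[Si](c1ccccc1)(c1ccccc1)C(C)(C)C
F7 | step 6 | (R)-4-{[(tert-butyldiphenylsilyl)oxy]methyl}-3-hydroxypent-4-enal | O=CC[C@@H](O)C(=C)CO[Si](c1ccccc1)(c1ccccc1)C(C)(C)C
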